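**Retrosynthetic overview**
- Target ⇐ global hydrogenolysis of the fully O-protected ester ⇐ acylation of 5,7-di-O-PMB-3',4'-di-O-benzyl-(−)-epicatechin with 4-(benzyloxy)benzoyl chloride (from 4-bromophenol by Br/Li exchange and CO2).
- Pyran (C) ring, the only ring that is built: O1–C2 by intramolecular Mitsunobu etherification of an anti-1,2-diol phenol, with inversion at C2 to give the 2,3-cis array.
- Key late coupling: C4–C4a by Cu-catalysed opening of a B-ring epoxy silyl ether (34 non-H atoms, both stereocentres in place) with an A-ring aryl Grignard reagent (35 non-H atoms).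
- Epoxide: catechol → dibenzyl ether → bromide → aryllithium + acrolein → Sharpless kinetic resolution → TBS ether.
- Aryl iodide: resorcinol → bis-PMB ether → Ir C–H borylation/oxidation (third oxygen) → ortho-iodination → TBS ether. Rings A, B and the benzoate ring come intact from the benzene starting materials; ring C is closed in step 15.

Assumption: PMBCl, BnBr, TBSCl, CO2 and the other small reagents are commercial and are not numbered; the target SMILES is read as the (2R,3R) [(−)-epicatechin] series.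

**A-ring fragment**

Step 1
Reactants: 1 resorcinol
Product: 2 1,3-bis[(4-methoxybenzyl)oxy]benzene
Conditions: PMBCl (2.2 eq), K2CO3, KI (cat.), DMF, 60 °C
Reagents that add atoms: 4-methoxybenzyl chloride, COc1ccc(CCl)cc1
Why: Williamson ether synthesis; PMB is used because every C–H on its ring is ortho to a substituent (inert in step 2) and it is removed with the benzyl groups in the final hydrogenolysis.

Step 2
Reactants: 2 1,3-bis[(4-methoxybenzyl)oxy]benzene
Product: 4 3,5-bis[(4-methoxybenzyl)oxy]phenol, via aryl pinacolboronate 3 (not isolated)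
Conditions: [Ir(OMe)(cod)]2 (1.5 mol%), dtbpy (3 mol%), HBpin (1.5 eq), THF, 80 °C; then Oxone, acetone/H2O, 0 °C→rt, 15 min
Reagents that add atoms: pinacolborane, CC1(C)OBOC1(C)C (boron of 3); Oxone (potassium peroxymonosulfate), [K+].[O-]S(=O)(=O)OO (oxygen of 4)
Why: Sterically controlled Ir-catalysed C–H borylation attacks the only C–H with no ortho substituent (C5 of the resorcinol ring), and one-pot oxidation of the C–B bond gives the phenol.

Step 3
Reactants: 4 3,5-bis[(4-methoxybenzyl)oxy]phenol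
Product: 5 2-iodo-3,5-bis[(4-methoxybenzyl)oxy]phenol
Conditions: NIS (1.0 eq), CH2Cl2, −40→0 °C
Reagents that add atoms: N-iodosuccinimide, O=C1CCC(=O)N1I
Why: Electrophilic aromatic iodination of the phenol at the ortho carbon next to the small OH, which is less hindered than C4 between two PMB ethers; the PMB rings do not react without acid.

Step 4
Reactants: 5 2-iodo-3,5-bis[(4-methoxybenzyl)oxy]phenol
Product: 6 tert-butyl{2-iodo-3,5-bis[(4-methoxybenzyl)oxy]phenoxy}dimethylsilane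
Conditions: TBSCl, imidazole, DMF, rt
Reagents that add atoms: tert-butyldimethylsilyl chloride, CC(C)(C)[Si](C)(C)Cl
Why: Standard imidazole-promoted silylation masks the phenol for the Grignard step and is later removed by fluoride without acid.

**B-ring fragment**

Step 5
Reactants: 7 catechol
Product: 8 1,2-bis(benzyloxy)benzene
Conditions: BnBr (2.2 eq), K2CO3, DMF, 60 °C
Reagents that add atoms: benzyl bromide, BrCc1ccccc1
Why: Williamson ether synthesis of both phenols.

Step 6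
Reactants: 8 1,2-bis(benzyloxy)benzene
Product: 9 1,2-bis(benzyloxy)-4-bromobenzene
Conditions: NBS (1.05 eq), MeCN, 0 °C→rt
Reagents that add atoms: N-bromosuccinimide, O=C1CCC(=O)N1Br
Why: Electrophilic aromatic bromination para to an alkoxy group of the activated catechol ring; the benzyl rings are much less reactive.

Step 7
Reactants: 9 1,2-bis(benzyloxy)-4-bromobenzene; 10 acrolein
Product: 12 rac-1-[3,4-bis(benzyloxy)phenyl]prop-2-en-1-ol, via aryllithium 11 (not isolated)
Conditions: n-BuLi, THF, −78 °C; acrolein, −78 °C; H2O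
Reagents that add atoms: n-butyllithium, [Li]CCCC (lithium of 11)
Why: Bromine–lithium exchange followed by 1,2-addition of the aryllithium to acrolein gives the racemic aryl vinyl carbinol.

Step 8
Reactants: 12 rac-1-[3,4-bis(benzyloxy)phenyl]prop-2-en-1-ol
Product: 13 (S)-[3,4-bis(benzyloxy)phenyl][(2R)-oxiran-2-yl]methanol
Conditions: Ti(OiPr)4 (0.2 eq), L-(+)-DIPT (0.24 eq), TBHP (0.45 eq, anhydrous), 4 Å MS, CH2Cl2, −20 °C
Reagents that add atoms: tert-butyl hydroperoxide, CC(C)(C)OO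
Why: Sharpless kinetic resolution: with L-(+)-DIPT the (R)-alcohol is epoxidised fast and anti (erythro)-selectively, which sets the oxirane centre as R and leaves the carbinol centre (now S by CIP) unchanged, while (S)-12 stays unreacted and is separated.

Step 9
Reactants: 13 (S)-[3,4-bis(benzyloxy)phenyl][(2R)-oxiran-2-yl]methanol
Product: 14 tert-butyl{(S)-[3,4-bis(benzyloxy)phenyl][(2R)-oxiran-2-yl]methoxy}dimethylsilane
Conditions: TBSCl, imidazole, DMF, 0 °C→rt
Reagents that add atoms: tert-butyldimethylsilyl chloride, CC(C)(C)[Si](C)(C)Cl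
Why: Silylation of the secondary alcohol under non-acidic conditions protects the carbinol from the Grignard reagent and leaves both stereocentres and the epoxide untouched.

**Acyl fragment**

Step 10
Reactants: 15 4-bromophenol
Product: 16 1-(benzyloxy)-4-bromobenzene
Conditions: BnBr, K2CO3, acetone, reflux
Reagents that add atoms: benzyl bromide, BrCc1ccccc1
Why: Williamson ether synthesis.

Step 11
Reactants: 16 1-(benzyloxy)-4-bromobenzene
Product: 18 4-(benzyloxy)benzoic acid, via aryllithium 17 (not isolated)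
Conditions: n-BuLi, THF, −78 °C; CO2; aq. HCl
Reagents that add atoms: n-butyllithium, [Li]CCCC (lithium of 17); carbon dioxide, O=C=O
Why: Bromine–lithium exchange and carboxylation of the aryllithium with CO2.

Step 12
Reactants: 18 4-(benzyloxy)benzoic acid
Product: 19 4-(benzyloxy)benzoyl chloride
Conditions: (COCl)2, DMF (cat.), CH2Cl2, 0 °C→rt
Reagents that add atoms: oxalyl chloride, O=C(Cl)C(=O)Cl
Why: Acid chloride formation through the Vilsmeier-type chloroiminium intermediate; the aryl benzyl ether is stable to these conditions.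

**Fragment union and end game**

Step 13
Reactants: 6 tert-butyl{2-iodo-3,5-bis[(4-methoxybenzyl)oxy]phenoxy}dimethylsilane; 14 tert-butyl{(S)-[3,4-bis(benzyloxy)phenyl][(2R)-oxiran-2-yl]methoxy}dimethylsilane
Product: 21 (1S,2R)-1-[3,4-bis(benzyloxy)phenyl]-1-[(tert-butyldimethylsilyl)oxy]-3-{2-[(tert-butyldimethylsilyl)oxy]-4,6-bis[(4-methoxybenzyl)oxy]phenyl}propan-2-ol, via arylmagnesium chloride 20 (not isolated)
Conditions: 6 (1.3 eq), i-PrMgCl·LiCl, THF, −20→0 °C; CuI (10 mol%), then 14, −30→0 °C; H2O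
Reagents that add atoms: isopropylmagnesium chloride (LiCl complex), CC(C)[Mg]Cl (Mg and Cl of 20)
Why: Iodine–magnesium exchange then Cu-catalysed SN2 opening of the terminal epoxide at CH2 forms the C4–C4a bond; neither stereocentre of 14 is involved, so the anti (1S,2R) array is carried over.

Step 14
Reactants: 21 (the bis-TBS ether from step 13)
Product: 22 (1S,2R)-1-[3,4-bis(benzyloxy)phenyl]-3-{2-hydroxy-4,6-bis[(4-methoxybenzyl)oxy]phenyl}propane-1,2-diol
Conditions: TBAF/AcOH (1:1, 3 eq), THF, 0 °C→rt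
Reagents that add atoms: none
Why: Buffered fluoride desilylation removes the aryl and alkyl TBS groups together; no acid is used, so the PMB ethers and the ionisable electron-rich benzylic carbinol keep their integrity.

Step 15
Reactants: 22 (the anti triol from step 14)
Product: 23 (2R,3R)-2-[3,4-bis(benzyloxy)phenyl]-5,7-bis[(4-methoxybenzyl)oxy]-3,4-dihydro-2H-chromen-3-ol
Conditions: PPh3 (1.5 eq), DIAD (1.5 eq), THF (0.02 M), 0 °C→rt
Reagents that add atoms: none
Why: Intramolecular Mitsunobu etherification: the phenol, the only acidic OH, displaces the activated benzylic oxygen in a 6-exo-tet SN2 reaction with inversion (1S → 2R), which turns the anti diol into the 2,3-cis chroman while C3 (R) is untouched.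

Step 16
Reactants: 23 (the protected epicatechin from step 15); 19 4-(benzyloxy)benzoyl chloride
Product: 24 (2R,3R)-2-[3,4-bis(benzyloxy)phenyl]-5,7-bis[(4-methoxybenzyl)oxy]-3,4-dihydro-2H-chromen-3-yl 4-(benzyloxy)benzoate
Conditions: 19 (1.5 eq), Et3N, DMAP (cat.), CH2Cl2, rt
Reagents that add atoms: none
Why: DMAP-catalysed acylation of the only free hydroxyl (the axial 3-OH) with the acid chloride; no stereocentre is affected.

Step 17
Reactants: 24 (the protected ester from step 16)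
Product: 25 epicatechin 3-O-p-hydroxybenzoate, (2R,3R)-2-(3,4-dihydroxyphenyl)-5,7-dihydroxy-3,4-dihydro-2H-chromen-3-yl 4-hydroxybenzoate
Conditions: H2 (1 atm), 20% Pd(OH)2/C, THF/MeOH, rt
Reagents that add atoms: none
Why: Global hydrogenolysis with Pearlman's catalyst cleaves the three benzyl and two PMB ethers, while the ester, the C2–O1 bond and both stereocentres survive at 1 atm and room temperature.

**Compound list**
1 | resorcinol (benzene-1,3-diol) | Oc1cccc(O)c1 | starting material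
2 | 1,3-bis[(4-methoxybenzyl)oxy]benzene | COc1ccc(COc2cccc(OCc3ccc(OC)cc3)c2)cc1 | intermediate
3 | 2-{3,5-bis[(4-methoxybenzyl)oxy]phenyl}-4,4,5,5-tetramethyl-1,3,2-dioxaborolane | COc1ccc(COc2cc(OCc3ccc(OC)cc3)cc(B3OC(C)(C)C(C)(C)O3)c2)cc1 | intermediate (not isolated)
4 | 3,5-bis[(4-methoxybenzyl)oxy]phenol | COc1ccc(COc2cc(O)cc(OCc3ccc(OC)cc3)c2)cc1 | intermediate
5 | 2-iodo-3,5-bis[(4-methoxybenzyl)oxy]phenol | COc1ccc(COc2cc(O)c(I)c(OCc3ccc(OC)cc3)c2)cc1 | intermediate
6 | tert-butyl{2-iodo-3,5-bis[(4-methoxybenzyl)oxy]phenoxy}dimethylsilane | COc1ccc(COc2cc(O[Si](C)(C)C(C)(C)C)c(I)c(OCc3ccc(OC)cc3)c2)cc1 | intermediate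
7 | catechol (benzene-1,2-diol) | Oc1ccccc1O | starting material
8 | 1,2-bis(benzyloxy)benzene | c1ccc(COc2ccccc2OCc2ccccc2)cc1 | intermediate
9 | 1,2-bis(benzyloxy)-4-bromobenzene | Brc1ccc(OCc2ccccc2)c(OCc2ccccc2)c1 | intermediate
10 | acrolein (prop-2-enal) | C=CC=O | starting material
11 | [3,4-bis(benzyloxy)phenyl]lithium | [Li]c1ccc(OCc2ccccc2)c(OCc2ccccc2)c1 | intermediate (not isolated)
12 | rac-1-[3,4-bis(benzyloxy)phenyl]prop-2-en-1-ol | C=CC(O)c1ccc(OCc2ccccc2)c(OCc2ccccc2)c1 | intermediate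
13 | (S)-[3,4-bis(benzyloxy)phenyl][(2R)-oxiran-2-yl]methanol | O[C@H]([C@H]1CO1)c1ccc(OCc2ccccc2)c(OCc2ccccc2)c1 | intermediate
14 | tert-butyl{(S)-[3,4-bis(benzyloxy)phenyl][(2R)-oxiran-2-yl]methoxy}dimethylsilane | CC(C)(C)[Si](C)(C)O[C@H]([C@H]1CO1)c1ccc(OCc2ccccc2)c(OCc2ccccc2)c1 | intermediate
15 | 4-bromophenol | Oc1ccc(Br)cc1 | starting material
16 | 1-(benzyloxy)-4-bromobenzene | Brc1ccc(OCc2ccccc2)cc1 | intermediate
17 | [4-(benzyloxy)phenyl]lithium | [Li]c1ccc(OCc2ccccc2)cc1 | intermediate (not isolated)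
18 | 4-(benzyloxy)benzoic acid | OC(=O)c1ccc(OCc2ccccc2)cc1 | intermediate
19 | 4-(benzyloxy)benzoyl chloride | ClC(=O)c1ccc(OCc2ccccc2)cc1 | intermediate
20 | {2-[(tert-butyldimethylsilyl)oxy]-4,6-bis[(4-methoxybenzyl)oxy]phenyl}magnesium chloride | COc1ccc(COc2cc(O[Si](C)(C)C(C)(C)C)c([Mg]Cl)c(OCc3ccc(OC)cc3)c2)cc1 | intermediate (not isolated)
21 | (1S,2R)-1-[3,4-bis(benzyloxy)phenyl]-1-[(tert-butyldimethylsilyl)oxy]-3-{2-[(tert-butyldimethylsilyl)oxy]-4,6-bis[(4-methoxybenzyl)oxy]phenyl}propan-2-ol | CC(C)(C)[Si](C)(C)O[C@H]([C@H](O)Cc1c(O[Si](C)(C)C(C)(C)C)cc(OCc2ccc(OC)cc2)cc1OCc1ccc(OC)cc1)c1ccc(OCc2ccccc2)c(OCc2ccccc2)c1 | intermediate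
22 | (1S,2R)-1-[3,4-bis(benzyloxy)phenyl]-3-{2-hydroxy-4,6-bis[(4-methoxybenzyl)oxy]phenyl}propane-1,2-diol | O[C@H]([C@H](O)Cc1c(O)cc(OCc2ccc(OC)cc2)cc1OCc1ccc(OC)cc1)c1ccc(OCc2ccccc2)c(OCc2ccccc2)c1 | intermediate
23 | (2R,3R)-2-[3,4-bis(benzyloxy)phenyl]-5,7-bis[(4-methoxybenzyl)oxy]-3,4-dihydro-2H-chromen-3-ol | O[C@@H]1Cc2c(OCc3ccc(OC)cc3)cc(OCc3ccc(OC)cc3)cc2O[C@@H]1c1ccc(OCc2ccccc2)c(OCc2ccccc2)c1 | intermediate
24 | (2R,3R)-2-[3,4-bis(benzyloxy)phenyl]-5,7-bis[(4-methoxybenzyl)oxy]-3,4-dihydro-2H-chromen-3-yl 4-(benzyloxy)benzoate | O=C(O[C@@H]1Cc2c(OCc3ccc(OC)cc3)cc(OCc3ccc(OC)cc3)cc2O[C@@H]1c1ccc(OCc2ccccc2)c(OCc2ccccc2)c1)c1ccc(OCc2ccccc2)cc1 | intermediate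
25 | epicatechin 3-O-p-hydroxybenzoate, (2R,3R) | O=C(O[C@@H]1Cc2c(O)cc(O)cc2O[C@@H]1c1ccc(O)c(O)c1)c1ccc(O)cc1 | target

**Step count and weak points**

Total step count: 17. Longest linear sequence: 10 steps (5, 6, 7, 8, 9, 13, 14, 15, 16, 17, from catechol 7).

Most likely to fail, step 8 (kinetic resolution): the electron-rich aryl vinyl carbinol may ionise on titanium or resolve with a low rate ratio. The fallback sets out from 12 and comes back at 13. Racemic 12 is resolved by enzymatic acylation instead (vinyl acetate, immobilised Candida antarctica lipase B, MTBE, 30 °C, about 50% conversion), which gives (R)-1-[3,4-bis(benzyloxy)phenyl]prop-2-en-1-yl acetate F1 and leaves (S)-12. Methanolysis (K2CO3, MeOH) gives (R)-1-[3,4-bis(benzyloxy)phenyl]prop-2-en-1-ol F2. This single enantiomer is then epoxidised to full conversion in the matched sense (Ti(OiPr)4, L-(+)-DIPT, TBHP, −20 °C) to give 13.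

Most likely to fail, step 13 (fragment coupling): the doubly ortho-substituted aryl Grignard reagent may exchange or add sluggishly. The fallback sets out from 4 (and uses 14) and comes back at 22. Phenol 4 is protected with SEMCl/i-Pr2NEt to give [2-({3,5-bis[(4-methoxybenzyl)oxy]phenoxy}methoxy)ethyl]trimethylsilane F3. Directed ortho-lithiation (n-BuLi, TMEDA, THF, −20 °C) between the OSEM and OPMB groups gives (2-{[2-(trimethylsilyl)ethoxy]methoxy}-4,6-bis[(4-methoxybenzyl)oxy]phenyl)lithium F4. F4 opens epoxide 14 at CH2 under BF3·OEt2 activation at −78 °C to give (1S,2R)-1-[3,4-bis(benzyloxy)phenyl]-1-[(tert-butyldimethylsilyl)oxy]-3-(2-{[2-(trimethylsilyl)ethoxy]methoxy}-4,6-bis[(4-methoxybenzyl)oxy]phenyl)propan-2-ol F5. TBAF in THF/DMPU at 60 °C then removes the SEM and TBS groups together to give triol 22.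

Most likely to fail, step 15 (Mitsunobu ring closure): activation of the C3 hydroxyl could lead to the five-membered ether or an epoxide, and partial ionisation at the benzylic carbon would erode the cis selectivity. The fallback sets out from 21 (and uses 19) and comes back at 24. Alcohol 21 is acylated first with 19 (Et3N, DMAP, CH2Cl2) to give (1S,2R)-1-[3,4-bis(benzyloxy)phenyl]-1-[(tert-butyldimethylsilyl)oxy]-3-{2-[(tert-butyldimethylsilyl)oxy]-4,6-bis[(4-methoxybenzyl)oxy]phenyl}propan-2-yl 4-(benzyloxy)benzoate F6. Buffered desilylation (TBAF/AcOH, THF, 0 °C) gives (1S,2R)-1-[3,4-bis(benzyloxy)phenyl]-1-hydroxy-3-{2-hydroxy-4,6-bis[(4-methoxybenzyl)oxy]phenyl}propan-2-yl 4-(benzyloxy)benzoate F7. With the C3 oxygen acylated, only the benzylic hydroxyl can be activated, and Mitsunobu closure (PPh3, DIAD, THF) gives 24 directly.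

**Further compounds**
F1 | step 8 | (R)-1-[3,4-bis(benzyloxy)phenyl]prop-2-en-1-yl acetate | C=C[C@@H](OC(C)=O)c1ccc(OCc2ccccc2)c(OCc2ccccc2)c1
F2 | step 8 | (R)-1-[3,4-bis(benzyloxy)phenyl]prop-2-en-1-ol | C=C[C@@H](O)c1ccc(OCc2ccccc2)c(OCc2ccccc2)c1
F3 | step 13 | [2-({3,5-bis[(4-methoxybenzyl)oxy]phenoxy}methoxy)ethyl]trimethylsilane | COc1ccc(COc2cc(OCOCC[Si](C)(C)C)cc(OCc3ccc(OC)cc3)c2)cc1
F4 | step 13 | (2-{[2-(trimethylsilyl)ethoxy]methoxy}-4,6-bis[(4-methoxybenzyl)oxy]phenyl)lithium | COc1ccc(COc2cc(OCOCC[Si](C)(C)C)c([Li])c(OCc3ccc(OC)cc3)c2)cc1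
F5 | step 13 | (1S,2R)-1-[3,4-bis(benzyloxy)phenyl]-1-[(tert-butyldimethylsilyl)oxy]-3-(2-{[2-(trimethylsilyl)ethoxy]methoxy}-4,6-bis[(4-methoxybenzyl)oxy]phenyl)propan-2-ol | CC(C)(C)[Si](C)(C)O[C@H]([C@H](O)Cc1c(OCOCC[Si](C)(C)C)cc(OCc2ccc(OC)cc2)cc1OCc1ccc(OC)cc1)c1ccc(OCc2ccccc2)c(OCc2ccccc2)c1
F6 | step 15 | (1S,2R)-1-[3,4-bis(benzyloxy)phenyl]-1-[(tert-butyldimethylsilyl)oxy]-3-{2-[(tert-butyldimethylsilyl)oxy]-4,6-bis[(4-methoxybenzyl)oxy]phenyl}propan-2-yl 4-(benzyloxy)benzoate | CC(C)(C)[Si](C)(C)O[C@H]([C@H](OC(=O)c1ccc(OCc2ccccc2)cc1)Cc1c(O[Si](C)(C)C(C)(C)C)cc(OCc2ccc(OC)cc2)cc1OCc1ccc(OC)cc1)c1ccc(OCc2ccccc2)c(OCc2ccccc2)c1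
F7 | step 15 | (1S,2R)-1-[3,4-bis(benzyloxy)phenyl]-1-hydroxy-3-{2-hydroxy-4,6-bis[(4-methoxybenzyl)oxy]phenyl}propan-2-yl 4-(benzyloxy)benzoate | O[C@H]([C@H](OC(=O)c1ccc(OCc2ccccc2)cc1)Cc1c(O)cc(OCc2ccc(OC)cc2)cc1OCc1ccc(OC)cc1)c1ccc(OCc2ccccc2)c(OCc2ccccc2)c1
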